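Numbering: bicyclo[3.2.1]octane with C1 (bridgehead, allyl), C2=C3 (OMe on C3), C4 (OAc), C5 (bridgehead, OMe), C6 (aryl), C7 (methyl), C8 (bridging C=O).
Bonds cut, in order: acetyl–O at C4; C4–H (back to the 4,8-dione); then together C5–C6 and C1–CH2 of the allyl group, with C6 returned to the oxygen on C8 and the allyl group to the oxygen on C4; then the benzylic O–C6 bond, the C6–C7 bond (styrene plus aroyl anhydride), and last the vinyl, formyl, hydroxyl and O-allyl groups on a syringol ring.
Feature that allows the key step: the ring C1–C2–C3–C4–C5–C8 bears oxygen on C3, C4, C5 and C8 and is a benzene ring that has lost its aromaticity. The allyl group on C1 lies para to the C4 oxygen and C6 hangs on C5, next to the oxygen-bearing C8, so the 4,8-dione (C23H28O7) is an isomer of the aromatic 6-allyloxy-5,7-dimethoxy-3-methyl-2-aryl-2,3-dihydrobenzofuran, differing by an O-to-C1 allyl shift and an O-to-C5 benzyl shift.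
Rings in the forward direction: the benzene ring is bought and ends as the six-membered ring; a dihydrofuran ring is closed on it for a time; the key step opens that ring and closes the cyclopentanone ring C1–C7–C6–C5–C8, which finishes the bicycle.
Stereochemistry: C7 comes from ligand-controlled hydrocupration of the styrene; C1, C5 and C6 are relayed from C7 in the key step; C4 comes from hydride addition to the ketone face syn to C8, the other face being covered by the endo aryl group.

Key step: step 11

Assumption: the (R,R) enantiomer of Ph-BPE is taken to give the R ketone in step 8. If the sense of induction proves opposite, the equally available (S,S) ligand is used and nothing else changes.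

Step 1
Reactants: 1 2,6-dimethoxyphenol (syringol); 2 allyl bromide
Product: 3 2-allyloxy-1,3-dimethoxybenzene
Conditions: K2CO3, acetone, reflux
Reagents that add atoms: none
Why: Williamson etherification, in which the phenoxide is the only nucleophile and the primary allylic bromide is displaced by SN2 at oxygen.

Step 2
Reactants: 3 2-allyloxy-1,3-dimethoxybenzene
Product: 5 3-allyloxy-2,4-dimethoxybenzaldehyde, via iminium salt 4 (not isolated)
Conditions: POCl3, DMF, 0 → 80 °C; then ice-water
Reagents that add atoms: N,N-dimethylformamide CN(C)C=O; water O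
Why: Vilsmeier–Haack formylation, which on 1,2,3-trialkoxybenzenes goes to the carbon para to one outer methoxy group and ortho to the other, because the twisted central alkoxy group activates its own para position least.

Step 3
Reactants: 5 3-allyloxy-2,4-dimethoxybenzaldehyde
Product: 7 3-allyloxy-2,4-dimethoxyphenol, via aryl formate 6 (not isolated)
Conditions: 30% aq H2O2, H2SO4 (cat.), MeOH, rt
Reagents that add atoms: hydrogen peroxide OO
Why: Acid-catalysed Dakin-type (Baeyer–Villiger) oxidation, in which the aryl group with ortho and para methoxy donors migrates to oxygen, the formate is methanolysed in the flask, and peracid-free hydrogen peroxide leaves the allyl alkene alone.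

Step 4
Reactants: 7 3-allyloxy-2,4-dimethoxyphenol
Product: 8 4-allyloxy-2-hydroxy-3,5-dimethoxybenzaldehyde
Conditions: MgCl2, Et3N, (CH2O)n, MeCN, reflux; then 1 M HCl
Reagents that add atoms: paraformaldehyde (as formaldehyde) C=O
Why: Casnati–Skattebøl ortho-formylation, in which the magnesium phenoxide delivers formaldehyde to the ortho carbon through a chelate and a second formaldehyde takes up the hydride, and only one ortho position of 7 carries hydrogen.

Step 5
Reactants: 8 4-allyloxy-2-hydroxy-3,5-dimethoxybenzaldehyde
Product: 9 4-allyloxy-3,5-dimethoxy-2-(methoxymethoxy)benzaldehyde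
Conditions: MOMCl, iPr2NEt, CH2Cl2, 0 °C → rt
Reagents that add atoms: chloromethyl methyl ether COCCl
Why: Standard methoxymethyl acetal protection of a phenol, chosen because it removes the acidic proton before the ylide and copper hydride steps and because one acid treatment later both unmasks it and closes the ring.

Step 6
Reactants: 9 4-allyloxy-3,5-dimethoxy-2-(methoxymethoxy)benzaldehyde; 10 methyltriphenylphosphonium bromide
Product: 11 2-allyloxy-1,3-dimethoxy-4-(methoxymethoxy)-5-vinylbenzene
Conditions: 10, KOtBu, THF, 0 °C; then 9, 0 °C → rt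
Reagents that add atoms: none
Why: Wittig methylenation with the non-stabilised ylide, to which the aryl ethers, the acetal and the allyl group are inert.

Step 7
Reactants: 12 3,4,5-trimethoxybenzoic acid (2 equiv)
Product: 13 3,4,5-trimethoxybenzoic anhydride
Conditions: DCC (0.5 equiv), CH2Cl2, rt; filtration
Reagents that add atoms: none
Why: Carbodiimide dehydration through the O-acylisourea, with half an equivalent of DCC stopping at the symmetrical anhydride.

Step 8
Reactants: 11 2-allyloxy-1,3-dimethoxy-4-(methoxymethoxy)-5-vinylbenzene; 13 3,4,5-trimethoxybenzoic anhydride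
Product: 14 (2R)-2-[4-allyloxy-3,5-dimethoxy-2-(methoxymethoxy)phenyl]-1-(3,4,5-trimethoxyphenyl)propan-1-one
Conditions: Cu(OAc)2 (5 mol %), (R,R)-Ph-BPE (5.5 mol %), (MeO)2MeSiH (1.5 equiv), THF, rt, stopped when 11 is consumed; aq NaHCO3
Reagents that add atoms: none
Why: Copper hydride catalysed enantioselective hydroacylation of a vinylarene with a symmetrical aroyl anhydride, in which ligand-controlled Markovnikov hydrocupration sets C7 at the benzylic copper species, acylation proceeds with retention, and the conjugated alkene reacts much faster than the isolated allyl ether alkene.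

Step 9
Reactants: 14 (2R)-2-[4-allyloxy-3,5-dimethoxy-2-(methoxymethoxy)phenyl]-1-(3,4,5-trimethoxyphenyl)propan-1-one
Product: 15 (2R)-2-[4-allyloxy-3,5-dimethoxy-2-(methoxymethoxy)phenyl]-1-(3,4,5-trimethoxyphenyl)propan-1-ol (both carbinol epimers, used together)
Conditions: NaBH4, CeCl3·7H2O, MeOH, -20 °C
Reagents that add atoms: none
Why: Cerium-buffered borohydride reduction (Luche conditions) of an aryl ketone, fast and nearly neutral so that the enolisable C7 centre is not epimerised, and the new carbinol centre needs no control because it is ionised later.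

Step 10
Reactants: 15 (2R)-2-[4-allyloxy-3,5-dimethoxy-2-(methoxymethoxy)phenyl]-1-(3,4,5-trimethoxyphenyl)propan-1-ol
Product: 17 (2R,3R)-6-allyloxy-5,7-dimethoxy-3-methyl-2-(3,4,5-trimethoxyphenyl)-2,3-dihydrobenzofuran, via free phenol 16 (not isolated)
Conditions: conc. HCl (cat.), MeOH, 50 °C
Reagents that add atoms: none
Why: Acid methanolysis of the methoxymethyl acetal followed by cyclodehydration, in which the 3,4,5-trimethoxybenzylic cation is caught by the neighbouring phenol in a 5-exo closure that places the aryl group trans to the methyl group, while C7 (C3 of the benzofuran) is not involved and the C2 configuration is of no consequence.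

Step 11
Reactants: 17 (2R,3R)-6-allyloxy-5,7-dimethoxy-3-methyl-2-(3,4,5-trimethoxyphenyl)-2,3-dihydrobenzofuran
Product: 21 (1S,5R,6R,7S)-1-allyl-3,5-dimethoxy-7-methyl-6-(3,4,5-trimethoxyphenyl)bicyclo[3.2.1]oct-2-ene-4,8-dione, via ortho dienone 18 (not isolated), via 3a-allyl dienone 19 (not isolated), via cation enolate 20 (not isolated)
Conditions: Sc(OTf)3 (1.0 equiv), 2,6-di-tert-butylpyridine (0.1 equiv), 4 Å MS, ClCH2CH2Cl, 70 °C; then H2O
Reagents that add atoms: none
Why: Proposed new method: Sc(OTf)3 on the allyl ether oxygen should set off a charge-accelerated [3,3] Claisen shift to a methoxy-bearing ortho carbon (18, the other ortho carbon being equivalent in outcome) and a [3,3] Cope shift on to the para carbon C1 (19), the two allyl inversions leaving the former OCH2 carbon, not the terminal one, bonded to C1, after which the O–C6 bond, now part of a vinylogous ester, ionises to the 3,4,5-trimethoxybenzylic cation and the metal-bound 2-methoxy-1,3-dione enolate (20) and C5 of that enolate captures C6. The closest known reaction types are the para-Claisen rearrangement of 2,6-disubstituted aryl allyl ethers, its thermal reverse from 3a-allyl hydrobenzofuranone neolignans, and the acid-catalysed rearrangement of such 3a-allyl dienones into bicyclo[3.2.1]octanoids, and what has no precedent is their coupling in one operation against the loss of aromaticity. The only ring closed is the cyclopentanone C1–C7–C6–C5–C8, by a 5-(enolexo)-exo-trig attack of the C4–C5 enolate on the cationic carbon, while the dihydrofuran ring opens. C7 is the one stereocentre carried in and directs the others: the allyl group can reach either face of C1 and the two C1 epimers exchange through the reversible shifts, but only the epimer with allyl cis to the C7 methyl group lets the cation close with the methyl group exo and the aryl group both trans to it and endo, stacked on the enolate as a contact ion pair, C5 then follows because the C7–C6 tether reaches only the ring face opposite to the allyl group, and C6 is set at the planar cation so that either C2 epimer of 17 converges. The step needs ionisation to wait for the allyl relay and the allyl group to settle only on C1, and the substrate secures both because the aryloxide of 17 is a poor leaving group until dearomatisation makes it a dione enolate and because both ortho carbons carry methoxy groups and offer no hydrogen for rearomatisation. A full equivalent of the chelating Lewis acid is used so that binding to the C4=O, C5-OMe, C8=O pocket of 21 pulls the reversible manifold towards the bridged dione, and the hindered pyridine keeps stray TfOH from ionising 17 early or cleaving the allyl ether.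

Step 12
Reactants: 21 (1S,5R,6R,7S)-1-allyl-3,5-dimethoxy-7-methyl-6-(3,4,5-trimethoxyphenyl)bicyclo[3.2.1]oct-2-ene-4,8-dione
Product: 22 (1S,4R,5S,6R,7S)-1-allyl-4-hydroxy-3,5-dimethoxy-7-methyl-6-(3,4,5-trimethoxyphenyl)bicyclo[3.2.1]oct-2-en-8-one
Conditions: NaBH4, CeCl3·7H2O, MeOH, -78 °C
Reagents that add atoms: none
Why: Luche 1,2-reduction, in which the cerium-activated hard borohydride adds to the enone carbonyl C4 rather than to C2 or to the C8 ketone flanked by two fully substituted bridgeheads, and it comes from the face syn to C8 because the endo aryl group on C6 covers the other face, so the hydroxyl group ends up endo (4R).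

Step 13
Reactants: 22 (1S,4R,5S,6R,7S)-1-allyl-4-hydroxy-3,5-dimethoxy-7-methyl-6-(3,4,5-trimethoxyphenyl)bicyclo[3.2.1]oct-2-en-8-one
Product: 23 (1S,4R,5S,6R,7S)-1-allyl-3,5-dimethoxy-7-methyl-8-oxo-6-(3,4,5-trimethoxyphenyl)bicyclo[3.2.1]oct-2-en-4-yl acetate (CNP0181407.1)
Conditions: Ac2O, pyridine, DMAP (cat.), CH2Cl2, rt
Reagents that add atoms: acetic anhydride CC(=O)OC(C)=O
Why: DMAP-catalysed acetylation of a secondary alcohol, which leaves the C4–O bond and therefore the C4 configuration untouched.

Compound list
1 | 2,6-dimethoxyphenol (syringol) | COc1cccc(OC)c1O | starting material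
2 | allyl bromide | C=CCBr | starting material
3 | 2-allyloxy-1,3-dimethoxybenzene | C=CCOc1c(OC)cccc1OC | intermediate
4 | (3-allyloxy-2,4-dimethoxybenzylidene)dimethylammonium chloride, formed in step 2 and not isolated | C[N+](C)=Cc1ccc(OC)c(OCC=C)c1OC.[Cl-] | intermediate
5 | 3-allyloxy-2,4-dimethoxybenzaldehyde | O=Cc1ccc(OC)c(OCC=C)c1OC | intermediate
6 | 3-allyloxy-2,4-dimethoxyphenyl formate, formed in step 3 and not isolated | O=COc1ccc(OC)c(OCC=C)c1OC | intermediate
7 | 3-allyloxy-2,4-dimethoxyphenol | COc1ccc(O)c(OC)c1OCC=C | intermediate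
8 | 4-allyloxy-2-hydroxy-3,5-dimethoxybenzaldehyde | COc1cc(C=O)c(O)c(OC)c1OCC=C | intermediate
9 | 4-allyloxy-3,5-dimethoxy-2-(methoxymethoxy)benzaldehyde | COCOc1c(C=O)cc(OC)c(OCC=C)c1OC | intermediate
10 | methyltriphenylphosphonium bromide | C[P+](c1ccccc1)(c1ccccc1)c1ccccc1.[Br-] | starting material
11 | 2-allyloxy-1,3-dimethoxy-4-(methoxymethoxy)-5-vinylbenzene | C=Cc1cc(OC)c(OCC=C)c(OC)c1OCOC | intermediate
12 | 3,4,5-trimethoxybenzoic acid | COc1cc(cc(OC)c1OC)C(O)=O | starting material
13 | 3,4,5-trimethoxybenzoic anhydride | COc1cc(cc(OC)c1OC)C(=O)OC(=O)c1cc(OC)c(OC)c(OC)c1 | intermediate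
14 | (2R)-2-[4-allyloxy-3,5-dimethoxy-2-(methoxymethoxy)phenyl]-1-(3,4,5-trimethoxyphenyl)propan-1-one | C[C@H](c1cc(OC)c(OCC=C)c(OC)c1OCOC)C(=O)c1cc(OC)c(OC)c(OC)c1 | intermediate
15 | (2R)-2-[4-allyloxy-3,5-dimethoxy-2-(methoxymethoxy)phenyl]-1-(3,4,5-trimethoxyphenyl)propan-1-ol, both carbinol epimers | C[C@H](c1cc(OC)c(OCC=C)c(OC)c1OCOC)C(O)c1cc(OC)c(OC)c(OC)c1 | intermediate
16 | 3-allyloxy-6-[(2R)-1-hydroxy-1-(3,4,5-trimethoxyphenyl)propan-2-yl]-2,4-dimethoxyphenol, both carbinol epimers, formed in step 10 and not isolated | C[C@H](c1cc(OC)c(OCC=C)c(OC)c1O)C(O)c1cc(OC)c(OC)c(OC)c1 | intermediate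
17 | (2R,3R)-6-allyloxy-5,7-dimethoxy-3-methyl-2-(3,4,5-trimethoxyphenyl)-2,3-dihydrobenzofuran (trans) | C[C@@H]1c2cc(OC)c(OCC=C)c(OC)c2O[C@H]1c3cc(OC)c(OC)c(OC)c3 | intermediate
18 | (2R,3R,5R)-5-allyl-5,7-dimethoxy-3-methyl-2-(3,4,5-trimethoxyphenyl)-2,3-dihydrobenzofuran-6(5H)-one, Claisen product, not isolated | C=CC[C@@]1(OC)C=C2C(=C(OC)C1=O)O[C@@H](c1cc(OC)c(OC)c(OC)c1)[C@@H]2C | intermediate
19 | (2R,3R,3aS)-3a-allyl-5,7-dimethoxy-3-methyl-2-(3,4,5-trimethoxyphenyl)-3,3a-dihydrobenzofuran-6(2H)-one, Cope product with allyl cis to methyl, not isolated | C=CC[C@]12C=C(OC)C(=O)C(OC)=C1O[C@@H](c1cc(OC)c(OC)c(OC)c1)[C@@H]2C | intermediate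
20 | ring-opened zwitterion, drawn metal-free: 6-allyl-2,4-dimethoxy-3-oxocyclohexa-1,4-dien-1-olate carrying on C6 the 1-(3,4,5-trimethoxyphenyl)propan-1-ylium-2-yl chain, not isolated | C=CC[C@@]1(C=C(OC)C(=O)C(OC)=C1[O-])[C@@H](C)[CH+]c1cc(OC)c(OC)c(OC)c1 | intermediate
21 | (1S,5R,6R,7S)-1-allyl-3,5-dimethoxy-7-methyl-6-(3,4,5-trimethoxyphenyl)bicyclo[3.2.1]oct-2-ene-4,8-dione (aryl endo, methyl exo) | C=CC[C@]12C=C(OC)C(=O)[C@](OC)(C1=O)[C@@H](c1cc(OC)c(OC)c(OC)c1)[C@@H]2C | intermediate
22 | (1S,4R,5S,6R,7S)-1-allyl-4-hydroxy-3,5-dimethoxy-7-methyl-6-(3,4,5-trimethoxyphenyl)bicyclo[3.2.1]oct-2-en-8-one | C=CC[C@]12C=C(OC)[C@@H](O)[C@](OC)(C1=O)[C@@H](c1cc(OC)c(OC)c(OC)c1)[C@@H]2C | intermediate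
23 | (1S,4R,5S,6R,7S)-1-allyl-3,5-dimethoxy-7-methyl-8-oxo-6-(3,4,5-trimethoxyphenyl)bicyclo[3.2.1]oct-2-en-4-yl acetate | C=CC[C@]12C=C(OC)[C@@H](OC(C)=O)[C@](OC)(C1=O)[C@@H](c1cc(OC)c(OC)c(OC)c1)[C@@H]2C | target

Total step count: 13. Longest linear sequence: 12 steps (steps 1–6 and 8–13, from 1). Step 7 is a one-step side branch.

Steps most likely to fail

Step 11.
- What may go wrong: the dearomatised dienones lie well above the aromatic ether, so the relay may stall before ionisation, or the equilibrium may stay on the aromatic side.
- Competing processes: loss of the allyl group as a cation with transfer to the trimethoxyphenyl ring, proton loss from C7 at the cation stage (which would also erode the enantiomeric purity), and closure of the other C1 epimer to the aryl-exo, methyl-endo diastereomer.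
- Fallback: the known cationic [5+2] cycloaddition of a p-quinone monoketal with an (E)-propenylarene, followed by resolution. It sets out from 2 and comes back at 21.
- Route: allyl bromide 2 O-alkylates purchased 2,3,4-trimethoxyphenol F1 (K2CO3, acetone) to 1-allyloxy-2,3,4-trimethoxybenzene F2. An ordinary thermal ortho-Claisen rearrangement (N,N-diethylaniline, 190 °C) gives 6-allyl-2,3,4-trimethoxyphenol F3. PhI(OAc)2 in MeOH oxidises this hydroquinone monoether to 6-allyl-2,3,4,4-tetramethoxycyclohexa-2,5-dien-1-one F4. SnCl4 in CH2Cl2 at -78 °C ionises the ketal, and purchased (E)-isoelemicin F5 bonds with its methyl-bearing carbon to the allyl-bearing ring carbon and with its benzylic carbon to the methoxy-bearing carbon on the other side of the carbonyl group.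
- Outcome: the stacked endo approach usual for this cycloaddition should give the aryl-endo, methyl-exo dione as the racemate of 21 and the (1R,5S,6S,7R) enantiomer F6. Preparative chromatography on a cellulose carbamate chiral phase separates the two, and 21 goes on to the Luche reduction.

Step 8.
- What may go wrong: slow hydrocupration of the electron-rich, ortho-substituted styrene, hydrocupration of the allyl ether followed by loss of the aryloxide (deallylation), over-reduction of the ketone, or partial enolisation of the ketone on isolation.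
- Fallback: the known oxidative [3+2] coupling of a p-methoxyphenol with a propenylarene, followed by resolution. It sets out from 7 and comes back at 17, so the formylation, protection, olefination, hydroacylation, reduction and cyclisation are bypassed.
- Route: phenol 7 and the propenylarene F5 are treated with PhI(OCOCF3)2 in HFIP–CH2Cl2 at 0 °C. The phenoxenium ion is attacked at its only hydrogen-bearing ortho carbon by the methyl-bearing alkene carbon, and the benzylic cation is closed by the phenol oxygen.
- Outcome: rearomatisation should give the trans dihydrobenzofuran as the racemate of 17 and the (2S,3S) enantiomer F7, which are separated on the same kind of chiral phase.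

Step 12.
- What may go wrong: competing hydride addition to the strained C8 ketone, giving mixtures of mono- and doubly reduced material.
- Fallback: reduce both carbonyl groups, differentiate the two alcohols by hindrance, and re-oxidise. It sets out from 21 and comes back at 23.
- Route: excess diisobutylaluminium hydride (CH2Cl2, -78 → 0 °C) should give the 4,8-diol F8. C4 is attacked from the face syn to C8 as before, and C8 from the side of the C2=C3 bridge, its configuration being of no consequence. One equivalent of Ac2O in pyridine at 0 °C should acetylate only the C4 hydroxyl group, because the C8 carbinol sits between two fully substituted bridgeheads, giving the 8-hydroxy 4-acetate F9. Dess–Martin periodinane (NaHCO3, CH2Cl2) then restores the C8 ketone and gives 23 directly.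

Further compounds
F1 | step 11 | 2,3,4-trimethoxyphenol (purchased) | COc1ccc(O)c(OC)c1OC
F2 | step 11 | 1-allyloxy-2,3,4-trimethoxybenzene | C=CCOc1ccc(OC)c(OC)c1OC
F3 | step 11 | 6-allyl-2,3,4-trimethoxyphenol | C=CCc1cc(OC)c(OC)c(OC)c1O
F4 | step 11 | 6-allyl-2,3,4,4-tetramethoxycyclohexa-2,5-dien-1-one | C=CCC1=CC(OC)(OC)C(OC)=C(OC)C1=O
F5 | step 11 | (E)-isoelemicin, 1,2,3-trimethoxy-5-[(E)-prop-1-enyl]benzene (purchased) | C/C=C/c1cc(OC)c(OC)c(OC)c1
F6 | step 11 | (1R,5S,6S,7R)-1-allyl-3,5-dimethoxy-7-methyl-6-(3,4,5-trimethoxyphenyl)bicyclo[3.2.1]oct-2-ene-4,8-dione (enantiomer of 21) | C=CC[C@@]12C=C(OC)C(=O)[C@@](OC)(C1=O)[C@H](c1cc(OC)c(OC)c(OC)c1)[C@H]2C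
F7 | step 8 | (2S,3S)-6-allyloxy-5,7-dimethoxy-3-methyl-2-(3,4,5-trimethoxyphenyl)-2,3-dihydrobenzofuran (enantiomer of 17) | C[C@H]1c2cc(OC)c(OCC=C)c(OC)c2O[C@@H]1c3cc(OC)c(OC)c(OC)c3
F8 | step 12 | (1S,4R,5R,6R,7S,8S)-1-allyl-3,5-dimethoxy-7-methyl-6-(3,4,5-trimethoxyphenyl)bicyclo[3.2.1]oct-2-ene-4,8-diol | C=CC[C@]12C=C(OC)[C@@H](O)[C@](OC)([C@H]1O)[C@@H](c1cc(OC)c(OC)c(OC)c1)[C@@H]2C
F9 | step 12 | (1S,4R,5R,6R,7S,8S)-1-allyl-8-hydroxy-3,5-dimethoxy-7-methyl-6-(3,4,5-trimethoxyphenyl)bicyclo[3.2.1]oct-2-en-4-yl acetate | C=CC[C@]12C=C(OC)[C@@H](OC(C)=O)[C@](OC)([C@H]1O)[C@@H](c1cc(OC)c(OC)c(OC)c1)[C@@H]2C
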